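**Retrosynthetic overview**

1. Ring B is opened at C4–C4a: intramolecular Friedel–Crafts alkylation of a veratryl cation by the ketone-bearing guaiacyl ring, para to its OH; this sets C4 trans to the C3 methyl.
2. The aryl ketone bond C1–C8a comes from an aryllithium and a γ-lactone. That lactone is made in the same flask from a γ-keto ester, so one operation closes first the lactone (transient) and then ring B.
3. The cis-2,3-dimethyl pair and its absolute configuration come from a catalytic enantioselective arylation of meso-2,3-dimethylsuccinic anhydride with a veratrylzinc reagent.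
4. The meso anhydride comes from 2,3-dimethylmaleic anhydride by syn-hydrogenation; both benzene rings are bought.
5. Ring order: anhydride ring (opened in the arylation) → γ-lactone (transient) → ring B.

Assumption: the ligand antipode in step 2 is the one that delivers (2S,3R)-6; both antipodes are available, so the sense of induction is a matter of choice and must be confirmed experimentally.

**Step 1**
Reactants: 1 2,3-dimethylmaleic anhydride
Product: 2 meso-2,3-dimethylsuccinic anhydride (cis-3,4-dimethyloxolane-2,5-dione)
Conditions: H2 (4 atm), 10% Pd/C, EtOAc, 23 °C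
Reagents that add atoms: none
Why: Heterogeneous catalytic hydrogenation adds both hydrogens to one face of the tetrasubstituted alkene (syn addition), so only the cis (meso) anhydride forms and the 2,3-cis methyl relationship of the target is fixed here.

**Step 2**
Reactants: 2 meso-2,3-dimethylsuccinic anhydride; 3 4-bromo-1,2-dimethoxybenzene
Product: 7 methyl (2S,3R)-4-(3,4-dimethoxyphenyl)-2,3-dimethyl-4-oxobutanoate, via aryllithium 4 (not isolated), via arylzinc triflate 5 (not isolated), via keto acid 6 (not isolated)
Conditions: 3, n-BuLi, THF, −78 °C; Zn(OTf)2, 0 °C; then 2, [Rh(cod)Cl]2 (4 mol %), TADDOL-derived phosphoramidite (8 mol %), DMF, 50 °C; 1 M HCl; then TMSCHN2, PhMe–MeOH, 0 °C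
Reagents that add atoms: (trimethylsilyl)diazomethane, C[Si](C)(C)C=[N+]=[N-]
Why: Rh-catalysed enantioselective desymmetrising acyl cross-coupling (Negishi-type) of a meso anhydride, in which the chiral Rh(I) complex inserts into one of the two enantiotopic C(O)–O bonds and transfers the aryl group from zinc, so the two existing methyl-bearing carbons become the (2S,3R) anti pair by catalyst control, and neutral TMSCHN2 esterification leaves the epimerisable centre α to the ketone untouched.

**Step 3**
Reactants: 7 methyl (2S,3R)-4-(3,4-dimethoxyphenyl)-2,3-dimethyl-4-oxobutanoate; 8 5-bromo-2-methoxyphenol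
Product: 12 schisandrone [(2S,3S,4R)-4-(3,4-dimethoxyphenyl)-7-hydroxy-6-methoxy-2,3-dimethyl-3,4-dihydronaphthalen-1(2H)-one], via lactone 9 (not isolated), via dilithiated phenol 10 (not isolated), via hydroxy ketone 11 (not isolated)
Conditions: L-Selectride (1.05 equiv), THF, −78 → 0 °C; then 10 (1.2 equiv; from 8, n-BuLi then t-BuLi, THF, −78 °C), −78 °C; then TFA, CH2Cl2, −78 → 0 °C
Reagents that add atoms: none
Why: Felkin–Anh hydride reduction of the aryl ketone gives a γ-alkoxide that lactonises onto the methyl ester (first new ring, whose C5 configuration is later erased), the aryllithium adds once to the lactone to give a stable lactolate, and on acidification the veratryl carbinol ionises to a benzylic cation that the tethered ring captures para to its OH in an intramolecular Friedel–Crafts alkylation through a chair-like transition state that puts the aryl group trans to the C3 methyl (4R), while C2 and C3 are carried over unchanged from 7.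

**Compound list**

1 | 2,3-dimethylmaleic anhydride (3,4-dimethylfuran-2,5-dione) | CC1=C(C)C(=O)OC1=O | starting material
2 | meso-2,3-dimethylsuccinic anhydride, (3R,4S)-3,4-dimethyloxolane-2,5-dione (cis) | O=C1[C@@H](C)[C@@H](C)C(=O)O1 | intermediate
3 | 4-bromo-1,2-dimethoxybenzene | COc1ccc(Br)cc1OC | starting material
4 | (3,4-dimethoxyphenyl)lithium | [Li]c1ccc(OC)c(OC)c1 | intermediate
5 | (3,4-dimethoxyphenyl)zinc trifluoromethanesulfonate | COc1ccc([Zn]OS(=O)(=O)C(F)(F)F)cc1OC | intermediate
6 | (2S,3R)-4-(3,4-dimethoxyphenyl)-2,3-dimethyl-4-oxobutanoic acid | OC(=O)[C@@H](C)[C@@H](C)C(=O)c1ccc(OC)c(OC)c1 | intermediate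
7 | methyl (2S,3R)-4-(3,4-dimethoxyphenyl)-2,3-dimethyl-4-oxobutanoate | COC(=O)[C@@H](C)[C@@H](C)C(=O)c1ccc(OC)c(OC)c1 | intermediate
8 | 5-bromo-2-methoxyphenol | COc1ccc(Br)cc1O | starting material
9 | (3S,4R,5R)-5-(3,4-dimethoxyphenyl)-3,4-dimethyloxolan-2-one (3,4-cis, 4,5-trans; major Felkin epimer, C5 is not carried into the product) | O=C1[C@@H](C)[C@@H](C)[C@H](c2ccc(OC)c(OC)c2)O1 | intermediate
10 | lithium 5-lithio-2-methoxyphenolate | [Li]Oc1cc([Li])ccc1OC | intermediate
11 | (2S,3R,4R)-4-(3,4-dimethoxyphenyl)-4-hydroxy-1-(3-hydroxy-4-methoxyphenyl)-2,3-dimethylbutan-1-one | COc1ccc(cc1O)C(=O)[C@@H](C)[C@@H](C)[C@@H](O)c1ccc(OC)c(OC)c1 | intermediate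
12 | schisandrone, (2S,3S,4R)-4-(3,4-dimethoxyphenyl)-7-hydroxy-6-methoxy-2,3-dimethyl-3,4-dihydronaphthalen-1(2H)-one | COc1cc2c(cc1O)C(=O)[C@@H](C)[C@@H](C)[C@@H]2c1ccc(OC)c(OC)c1 | target

**Totals**

Total step count: 3 (isolated products 2, 7 and 12).
Longest linear sequence: 3 (1 → 2 → 7 → 12); 3 and 8 are bought.

**Steps most likely to fail, with fallbacks**

Step 3 is the most exposed. Three reactions share one flask, and each has its own failure mode:
- Lactonisation may be incomplete before the aryllithium is added, which opens the way to double addition on the open ester.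
- After acidification the ketone oxygen can trap the C4 cation as a cyclic enol ether, and its re-protonation would scramble C2.
- The cation can lose a proton to give the styrene, which would scramble C3.
- Guaiacol from the excess of 10 can intercept the cation.
- The ring can close ortho instead of para to the OH.
- The product must not meet base, because the all-trans C2 epimer is of similar or slightly lower energy (my estimate).

The fallback sets out from 7 and comes back at 12. 7 is reduced with NaBH4 in MeOH and lactonised with TsOH to give isolated lactone 9. 9 is opened with Me(MeO)NH·HCl/AlMe3 to the hydroxy Weinreb amide F1, which is silylated at once (TBSOTf, 2,6-lutidine) to the silyl ether F2. Dianion 10 is acylated by F2 (Weinreb ketone synthesis, no over-addition and no lactol) to give the purified γ-silyloxy aryl ketone F3. F3 is ionised at the benzylic C–OTBS bond (BF3·OEt2 or TFA in CH2Cl2/HFIP, −40 °C) and cyclises to 12. The silyl ether keeps the ketone from forming a lactol or enol ether before the cation exists.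

Step 2 is second. The electron-rich arylzinc may give lower ee or yield than simpler aryl groups, and the centre α to the new ketone can epimerise if the work-up is basic. The fallback sets out from 2 and comes back at 7. 2 is opened with methanol under quinidine mediation (toluene, −55 °C; quinine gives the antipode) to the hemiester (2R,3S)-4-methoxy-2,3-dimethyl-4-oxobutanoic acid F4. F4 is converted with oxalyl chloride into the acid chloride F5. F5 acylates 1,2-dimethoxybenzene (SnCl4, CH2Cl2, −20 °C) para to a methoxy group to give 7.

Step 1 is the least risky. The tetrasubstituted alkene may hydrogenate slowly, and any trans anhydride would carry through as racemic material. The fallback sets out from 1 and comes back at 2. 1 is hydrolysed with aqueous NaOH to disodium 2,3-dimethylmaleate F6. F6 is hydrogenated in water (Raney Ni, 50 atm) and acidified to meso-2,3-dimethylsuccinic acid F7, which is freed from any racemic acid by crystallisation. F7 is closed with refluxing acetyl chloride to 2.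

**Further compounds**

F1 | step 3 | (2S,3R,4R)-4-(3,4-dimethoxyphenyl)-4-hydroxy-N-methoxy-N,2,3-trimethylbutanamide | CON(C)C(=O)[C@@H](C)[C@@H](C)[C@@H](O)c1ccc(OC)c(OC)c1
F2 | step 3 | (2S,3R,4R)-4-[tert-butyl(dimethyl)silyl]oxy-4-(3,4-dimethoxyphenyl)-N-methoxy-N,2,3-trimethylbutanamide | CON(C)C(=O)[C@@H](C)[C@@H](C)[C@@H](O[Si](C)(C)C(C)(C)C)c1ccc(OC)c(OC)c1
F3 | step 3 | (2S,3R,4R)-4-[tert-butyl(dimethyl)silyl]oxy-4-(3,4-dimethoxyphenyl)-1-(3-hydroxy-4-methoxyphenyl)-2,3-dimethylbutan-1-one | COc1ccc(cc1O)C(=O)[C@@H](C)[C@@H](C)[C@@H](O[Si](C)(C)C(C)(C)C)c1ccc(OC)c(OC)c1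
F4 | step 2 | (2R,3S)-4-methoxy-2,3-dimethyl-4-oxobutanoic acid | COC(=O)[C@@H](C)[C@@H](C)C(=O)O
F5 | step 2 | methyl (2S,3R)-4-chloro-2,3-dimethyl-4-oxobutanoate | COC(=O)[C@@H](C)[C@@H](C)C(=O)Cl
F6 | step 1 | disodium (2Z)-2,3-dimethylbut-2-enedioate | [Na+].[Na+].[O-]C(=O)/C(C)=C(/C)C(=O)[O-]
F7 | step 1 | meso-(2R,3S)-2,3-dimethylbutanedioic acid | OC(=O)[C@@H](C)[C@@H](C)C(=O)O
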